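The south-east run is our one guide to the flask.

| flask | substrate | solid partner | remark | time |
|---|---|---|---|---|
| south-east | 2.1 M | 1.5 M | run made earlier |  |
| flask | 1.5 M | 1.50 M |  | 2.5 h |

- south-east (time / h: target / %, substrate / %): 0.667: 5.7, 44.8; 0.833: 8.3, 43.9; 1.33: 14.8, 40.3; 2.00: 17.0, 37.8; 2.50: 17.6, 37.9

(each reading ± 0.3 percentage points)

- given per volume of solution although it is solid: solid partner
- at the start none of the solid partner is in solution

- time up to 2.5 h at which target stands highest
- the amount of target, in percent of the substrate charged, at that time

In the south-east run target flattens while substrate still stands at 37.9 %: the last interval adds 0.6 percentage points, far less than that substrate. So we suspect the solid partner is the limiting reagent, and we carry the partner yield 0.246, target formed as a fraction of the solid partner charged. Target share is then partner yield times equivalents of solid partner. Going from 0.714 equivalents in the run to 1.00 in the flask is a step of 0.146 decades above 17.6 %, which gives 24.6 %.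

Two doubts remain. That last rise is thin against a scatter of 0.3 points, so the top might already have passed; but target falls in no interval, so we take 2.5 h. And a yield of a quarter leaves the rest of the solid unaccounted for, and one run cannot show that this share holds at lower substrate. If target were instead a fixed fraction of the charge, the flask would stay at 17.6 %. But substrate stood unused while target flattened, so we keep 24.6 %.

The forecast gives 24 % at 2.5 h, slightly below our figure, noting that “Lower concentration could reduce this somewhat”.

The flask gives 21.8 % at 2.50 h, and both forecast values stand within their margins.

    substrate ⇌ open intermediate (K = 1.18, k = 0.0590 min⁻¹)
    fresh partner → second intermediate (k = 0.0806 min⁻¹)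
    open intermediate + second intermediate → target (k = 0.0406 M⁻¹ min⁻¹)
    2 second intermediate → homo product (k = 0.0400 M⁻¹ min⁻¹)
    fresh partner → decomposed reagent (k = 0.191 min⁻¹)
    solid partner ⇌ fresh partner, rate k6*(cs6 - [fresh partner]) while solid is left; crystals form when [fresh partner] > cs6 (solubility = 1.20 M, k = 0.0217 min⁻¹)

That is a partner yield of 0.218 in the flask, against the carried 0.246. A neighbouring flask is charged with 0.90 M of solid partner, 0.600 equiv to substrate, with the other charges and the time held. That is a step of −0.222 decades in solid partner, and the carried yield gives it 14.8 % of the substrate charged. The neighbouring flask reaches 14.1 %, with 0 % of its solid partner left, solid or dissolved, and 39 % of its substrate still there.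

The runs are simulated on assumed constants.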